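**Retrosynthetic overview**
1. Feature: the tetrahydrofuran ring is O1, C2–C5, with C3′ and C4′ as the exocyclic carbons. Both aryl groups lie on one face and both CH2OAc arms on the other, so a mirror plane containing O1 and bisecting C3–C4 makes the compound meso. The C3–C4–C5 unit has a cation-stabilising catechol-type aryl on C5 and a carboxyl-level C3′ on C3, so it is a latent 2-arylcyclopropane-1,1-diester, and C2=O1 is an aryl aldehyde.
2. Endgame: the free catechols come from benzyl ethers (last step), the diacetate from the meso 3,4-bis(hydroxymethyl) diol, and the diol from a cis-fused γ-lactone (C3′(=O)–O–C4′H2) whose ring fusion enforces 3,4-cis.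
3. The lactone comes from a tetrahydrofuran-3,3-diester: C4′–OH closes on the ester on its own face, and the surplus angular ester is removed by dealkoxycarbonylation.
4. Key disconnection O1–C5 and C2–C3: Lewis-acid (3+2) annulation of a cis-2-aryl-3-(silyloxymethyl)cyclopropane-1,1-diester with 3,4-bis(benzyloxy)benzaldehyde.
5. The cyclopropane comes from a Z-alkene and dimethyl diazomalonate (Rh). The Z-alkene comes from the aryl bromide and TBS propargyl ether (Sonogashira, Lindlar). Ring order: cyclopropane, tetrahydrofuran, temporary lactone.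

Key step: step 5

Remark: the target (2R,3S,4R,5S) is meso and therefore achiral, so relative stereocontrol alone delivers the drawn stereoisomer; all chiral intermediates are racemates and their SMILES show one enantiomer.

**Step 1**
Reactants: 1 4-bromo-1,2-bis(benzyloxy)benzene; 2 tert-butyldimethyl(prop-2-yn-1-yloxy)silane
Product: 3 tert-butyl({3-[3,4-bis(benzyloxy)phenyl]prop-2-yn-1-yl}oxy)dimethylsilane
Conditions: Pd(PhCN)2Cl2 (3 mol %), t-Bu3P·HBF4 (6 mol %), CuI (2 mol %), i-Pr2NH (2 equiv), dioxane, rt
Reagents that add atoms: none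
Why: Sonogashira coupling; the bulky electron-rich phosphine should allow oxidative addition of the electron-rich aryl bromide at room temperature, and the silyl and benzyl ethers are inert.

**Step 2**
Reactants: 3 aryl propargyl silyl ether
Product: 4 (Z)-tert-butyl({3-[3,4-bis(benzyloxy)phenyl]prop-2-en-1-yl}oxy)dimethylsilane
Conditions: H2 (1 atm), Lindlar catalyst (Pd/CaCO3–Pb), quinoline, EtOAc, rt, stopped after 1 equiv H2
Reagents that add atoms: none
Why: Lindlar semihydrogenation; syn delivery of hydrogen on the poisoned palladium surface should give the Z-alkene, quinoline holds back over-reduction, and benzyl ethers are not cleaved on this catalyst.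

**Step 3**
Reactants: 5 dimethyl malonate
Product: 6 dimethyl diazomalonate
Conditions: p-ABSA (1.05 equiv), Et3N, MeCN, 0 °C to rt
Reagents that add atoms: 4-acetamidobenzenesulfonyl azide (p-ABSA), CC(=O)Nc1ccc(cc1)S(=O)(=O)N=[N+]=[N-]
Why: Regitz diazo transfer to an activated methylene; the sulfonamide by-product is removed by filtration.

**Step 4**
Reactants: 4 Z-alkene; 6 dimethyl diazomalonate
Product: 7 (±)-dimethyl cis-2-[3,4-bis(benzyloxy)phenyl]-3-{[(tert-butyldimethylsilyl)oxy]methyl}cyclopropane-1,1-dicarboxylate (aryl and CH2OTBS on the same face)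
Conditions: Rh2(esp)2 (1 mol %), CH2Cl2, 0 °C to rt, 6 (1.5 equiv) added by syringe pump; chromatography on Et3N-deactivated silica
Reagents that add atoms: none
Why: Rhodium(II)-carbene cyclopropanation; the concerted, asynchronous addition keeps the alkene geometry, so the Z-alkene fixes the cis relation of the two new stereocentres (future C4 and C5), and the electron-rich styrene double bond is the most reactive site for the electrophilic carbene.

**Step 5**
Reactants: 7 cis-cyclopropane diester; 8 3,4-bis(benzyloxy)benzaldehyde
Product: 10 (±)-dimethyl 2,5-cis-4,5-trans-2,5-bis[3,4-bis(benzyloxy)phenyl]-4-{[(tert-butyldimethylsilyl)oxy]methyl}tetrahydrofuran-3,3-dicarboxylate, via oxocarbenium malonate zwitterion 9 (not isolated)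
Conditions: 8 (3 equiv), Sn(OTf)2 (10 mol %), 4 Å MS, CH2Cl2, −40 to 0 °C; Et3N quench
Reagents that add atoms: none
Why: Two-point binding of Sn(II) to the ester carbonyls of 7 weakens the C3–C5 bond, the carbonyl oxygen of 8 enters at C5 opposite to the departing malonate carbon (O1–C5), and the tin malonate of 9 then adds to the oxocarbenium carbon (C2–C3). The closest known reaction type is the Lewis-acid-catalysed formal (3+2) annulation of 2-aryl- and 2,3-disubstituted cyclopropane-1,1-diesters with aldehydes, which gives 2,5-cis tetrahydrofurans. The one new ring, the tetrahydrofuran, closes by an aldol-type 5-(enolexo)-endo-trig attack of C3 on C2=O1+. Because O1 arrives anti to the leaving C3, the aryl group and the C4 side chain, syn on the three-membered ring, end up anti on the five-membered ring (4,5-trans, C4 itself untouched); C2 is set in an envelope transition state with an E-oxocarbenium ion in which both aryl groups and the C4 side chain are pseudo-equatorial, which gives 2,5-cis. The step needs cleavage of C3–C5 and not C3–C4, which the 3,4-dialkoxyaryl donor secures because only C5 can carry positive charge, and it needs capture faster than ring re-closure, which the excess of the electron-rich, strongly nucleophilic aldehyde and the low temperature should secure. The early amine quench guards against Lewis-acid retro-aldol epimerisation at C2, and the TBS and benzyl ethers should tolerate catalytic Sn(OTf)2 below 0 °C.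

**Step 6**
Reactants: 10 tetrahydrofuran diester
Product: 12 (±)-methyl 4,6-bis[3,4-bis(benzyloxy)phenyl]-3-oxotetrahydro-1H-furo[3,4-c]furan-3a(3H)-carboxylate (cis-fused; both aryl groups on the convex face; angular ester on former C3), via hydroxy diester 11 (not isolated)
Conditions: TBAF (1.2 equiv), THF, 0 °C to rt; H2O
Reagents that add atoms: none
Why: Fluoride desilylation followed by spontaneous 5-exo-trig lactonisation (intramolecular transesterification); the C4′ oxygen can reach only the C3 ester on its own face, which turns C3 into a stereocentre with the lactone carbonyl C3′ cis to C4′.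

**Step 7**
Reactants: 12 angular ester lactone
Product: 15 (±)-4,6-bis[3,4-bis(benzyloxy)phenyl]tetrahydro-1H,3H-furo[3,4-c]furan-1-one (cis-fused; both aryl groups on the convex face), via lithium carboxylate 13 (not isolated), via lactone enolate 14 (not isolated)
Conditions: LiCl (3 equiv), H2O (3 equiv), DMSO, 145 °C
Reagents that add atoms: none
Why: Krapcho dealkoxycarbonylation; chloride removes the methyl group by SN2 whatever the crowding at the angular carbonyl, 13 loses CO2, and 14 can be protonated only to the cis-fused bicyclo[3.3.0] lactone, which places C3–H on the aryl face (2,3-trans, 3,4-cis), while β-elimination of O1 is held back because the C2–O1 bond lies near the nodal plane of the enolate.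

**Step 8**
Reactants: 15 cis-fused lactone
Product: 16 meso-{(2R,3S,4R,5S)-2,5-bis[3,4-bis(benzyloxy)phenyl]tetrahydrofuran-3,4-diyl}dimethanol
Conditions: LiAlH4 (1.5 equiv), THF, 0 °C to rt; H2O/aq NaOH work-up
Reagents that add atoms: none
Why: Hydride reduction of a lactone to the 1,4-diol; no stereocentre is touched, the two arms become identical so both enantiomers of 15 converge on one meso diol, and benzyl ethers are inert.

**Step 9**
Reactants: 16 meso diol
Product: 17 meso-{(2R,3S,4R,5S)-2,5-bis[3,4-bis(benzyloxy)phenyl]tetrahydrofuran-3,4-diyl}bis(methylene) diacetate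
Conditions: Ac2O (3 equiv), pyridine, DMAP (cat.), CH2Cl2, rt
Reagents that add atoms: acetic anhydride, CC(=O)OC(C)=O
Why: DMAP-catalysed O-acylation of the two primary alcohols while all four phenols are still masked, so only the required oxygens are acetylated.

**Step 10**
Reactants: 17 tetrabenzyl diacetate
Product: 18 [(2R,3S,4R,5S)-2,5-bis(3,4-dihydroxyphenyl)tetrahydrofuran-3,4-diyl]bis(methylene) diacetate (target)
Conditions: H2 (1 atm), 10 % Pd/C, EtOAc–THF, rt, stopped as soon as 17 and the partly debenzylated species are consumed; filtration under Ar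
Reagents that add atoms: none
Why: Catalytic hydrogenolysis; unhindered aryl benzyl ethers are cleaved much faster than the flanked ring C2–O1 and C5–O1 bonds in a neutral aprotic medium, acetates are inert and no stereocentre is touched.

**Compound list**
1 | 4-bromo-1,2-bis(benzyloxy)benzene | Brc1ccc(OCc2ccccc2)c(OCc2ccccc2)c1 | starting material
2 | tert-butyldimethyl(prop-2-yn-1-yloxy)silane | C#CCO[Si](C)(C)C(C)(C)C | starting material
3 | tert-butyl({3-[3,4-bis(benzyloxy)phenyl]prop-2-yn-1-yl}oxy)dimethylsilane | CC(C)(C)[Si](C)(C)OCC#Cc1ccc(OCc2ccccc2)c(OCc2ccccc2)c1 | intermediate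
4 | (Z)-tert-butyl({3-[3,4-bis(benzyloxy)phenyl]prop-2-en-1-yl}oxy)dimethylsilane | CC(C)(C)[Si](C)(C)OC/C=C\c1ccc(OCc2ccccc2)c(OCc2ccccc2)c1 | intermediate
5 | dimethyl malonate | COC(=O)CC(=O)OC | starting material
6 | dimethyl diazomalonate | COC(=O)C(=[N+]=[N-])C(=O)OC | intermediate
7 | (±)-dimethyl cis-2-[3,4-bis(benzyloxy)phenyl]-3-{[(tert-butyldimethylsilyl)oxy]methyl}cyclopropane-1,1-dicarboxylate | COC(=O)C1(C(=O)OC)[C@H](CO[Si](C)(C)C(C)(C)C)[C@@H]1c2ccc(OCc3ccccc3)c(OCc3ccccc3)c2 | intermediate
8 | 3,4-bis(benzyloxy)benzaldehyde | O=Cc1ccc(OCc2ccccc2)c(OCc2ccccc2)c1 | starting material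
9 | oxocarbenium malonate zwitterion (O1–C5 formed, C2–C3 still open; drawn without tin) | COC(=O)[C-](C(=O)OC)[C@H](CO[Si](C)(C)C(C)(C)C)[C@@H](c2ccc(OCc3ccccc3)c(OCc3ccccc3)c2)[O+]=Cc2ccc(OCc3ccccc3)c(OCc3ccccc3)c2 | intermediate
10 | (±)-dimethyl 2,5-cis-4,5-trans-2,5-bis[3,4-bis(benzyloxy)phenyl]-4-{[(tert-butyldimethylsilyl)oxy]methyl}tetrahydrofuran-3,3-dicarboxylate | COC(=O)C1(C(=O)OC)[C@H](CO[Si](C)(C)C(C)(C)C)[C@@H](c2ccc(OCc3ccccc3)c(OCc3ccccc3)c2)O[C@H]1c2ccc(OCc3ccccc3)c(OCc3ccccc3)c2 | intermediate
11 | hydroxy diester (desilylated 10) | COC(=O)C1(C(=O)OC)[C@H](CO)[C@@H](c2ccc(OCc3ccccc3)c(OCc3ccccc3)c2)O[C@H]1c2ccc(OCc3ccccc3)c(OCc3ccccc3)c2 | intermediate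
12 | (±)-methyl 4,6-bis[3,4-bis(benzyloxy)phenyl]-3-oxotetrahydro-1H-furo[3,4-c]furan-3a(3H)-carboxylate, cis-fused, aryl groups convex | COC(=O)[C@@]12C(=O)OC[C@@H]1[C@@H](c3ccc(OCc4ccccc4)c(OCc4ccccc4)c3)O[C@H]2c3ccc(OCc4ccccc4)c(OCc4ccccc4)c3 | intermediate
13 | lithium carboxylate from demethylation of 12 | [Li+].[O-]C(=O)[C@@]12C(=O)OC[C@@H]1[C@@H](c3ccc(OCc4ccccc4)c(OCc4ccccc4)c3)O[C@H]2c3ccc(OCc4ccccc4)c(OCc4ccccc4)c3 | intermediate
14 | lithium lactone enolate (C3 planar) | [Li+].[O-]C1=C2[C@H](CO1)[C@@H](c3ccc(OCc4ccccc4)c(OCc4ccccc4)c3)O[C@H]2c3ccc(OCc4ccccc4)c(OCc4ccccc4)c3 | intermediate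
15 | (±)-4,6-bis[3,4-bis(benzyloxy)phenyl]tetrahydro-1H,3H-furo[3,4-c]furan-1-one, cis-fused, aryl groups convex | O=C1OC[C@@H]2[C@@H](c3ccc(OCc4ccccc4)c(OCc4ccccc4)c3)O[C@@H](c3ccc(OCc4ccccc4)c(OCc4ccccc4)c3)[C@H]12 | intermediate
16 | meso-{(2R,3S,4R,5S)-2,5-bis[3,4-bis(benzyloxy)phenyl]tetrahydrofuran-3,4-diyl}dimethanol | OC[C@@H]1[C@H](CO)[C@@H](c2ccc(OCc3ccccc3)c(OCc3ccccc3)c2)O[C@H]1c2ccc(OCc3ccccc3)c(OCc3ccccc3)c2 | intermediate
17 | meso-{(2R,3S,4R,5S)-2,5-bis[3,4-bis(benzyloxy)phenyl]tetrahydrofuran-3,4-diyl}bis(methylene) diacetate | CC(=O)OC[C@@H]1[C@H](COC(C)=O)[C@@H](c2ccc(OCc3ccccc3)c(OCc3ccccc3)c2)O[C@H]1c2ccc(OCc3ccccc3)c(OCc3ccccc3)c2 | intermediate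
18 | [(2R,3S,4R,5S)-2,5-bis(3,4-dihydroxyphenyl)tetrahydrofuran-3,4-diyl]bis(methylene) diacetate | CC(=O)OC[C@@H]1[C@H](COC(C)=O)[C@@H](c2ccc(O)c(O)c2)O[C@H]1c1ccc(O)c(O)c1 | target

**Total step count:** 10. **Longest linear sequence:** 9 (steps 1, 2, 4–10 from 1; step 3 is a one-step branch).

**Steps most likely to fail**

Step 5.
- What may go wrong: ionisation of the Lewis-acid-bound cis-cyclopropane may run ahead of capture by the weakly nucleophilic carbonyl oxygen. The ring could then re-close with rotation to the trans isomer, or C4 could lose its proton. Either path erodes the inversion at C5 and the mass balance.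
- Fallback, from 7 and 8 back to 10: the annulation is split into two separate bond formations.
- NaBH4 in MeOH reduces 8 to 3,4-bis(benzyloxy)benzyl alcohol F1.
- This far better oxygen nucleophile should open 7 at C5 with inversion under much milder activation (Cu(OTf)2, 5 mol %, CH2Cl2, 0 °C; Lewis-acid-catalysed alcoholysis of donor–acceptor cyclopropanes).
- The product is the γ-benzyloxy malonate F2, with O1–C5 in place and the 4,5-anti relation.
- DDQ with LiClO4 and 2,6-dichloropyridine in 1,2-dichloroethane then removes hydride from the unhindered, electron-rich ArCH2–O group. This is oxidative C–H cleavage as in dialkoxybenzyl ether chemistry, a cross-dehydrogenative coupling of a benzylic ether with a malonate.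
- The malonate carbon closes on the cationic C2 through the same envelope and gives 10.

Step 4.
- What may go wrong: carbene transfer to the hindered Z-disubstituted alkene may be slow. Carbene dimerisation, attack on the electron-rich arenes or benzylic C–H insertion could then compete. A stepwise addition to this very electron-rich styrene could also leak the Z geometry.
- Fallback, from 3 and 6 back to 7 (step 2 is bypassed): Rh2(OAc)4-catalysed cyclopropenation of alkyne 3 with 6 gives the cyclopropene diester F3.
- Diimide, generated from 2-nitrobenzenesulfonyl hydrazide and Et3N, then adds two hydrogens suprafacially to the strained C=C.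
- The cis relation follows from syn addition and not from alkene geometry. Both faces are equivalent because C1 carries two identical esters. Diimide leaves the benzyl ethers and the benzylic cyclopropane bond alone.

Step 10.
- What may go wrong: once the para-hydroxy groups are free, the ring C2–O1 and C5–O1 bonds become p-hydroxybenzylic and could be hydrogenolysed, opening the tetrahydrofuran. Removal of all four benzyl groups may still be incomplete at that point. The catechols can also oxidise in air on the catalyst.
- Fallback, from 17 directly to 18: non-reductive debenzylation with BCl3 (excess) and pentamethylbenzene in CH2Cl2 at −78 °C, followed by a MeOH quench.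
- The benzyl groups are transferred as cations to the arene scavenger, so no hydrogen or metal surface is present.
- Acetates tolerate these conditions, and the boron-bound catecholates formed are poorer donors, which should restrain ionisation of the ring ethers.
- This fallback makes no compound outside the list (F0).

**Further compounds**
F1 | step 5 | 3,4-bis(benzyloxy)benzyl alcohol | OCc1ccc(OCc2ccccc2)c(OCc2ccccc2)c1
F2 | step 5 | (±)-dimethyl 2-{1-[3,4-bis(benzyloxy)phenyl]-1-{[3,4-bis(benzyloxy)benzyl]oxy}-3-[(tert-butyldimethylsilyl)oxy]propan-2-yl}malonate (γ-benzyloxy malonate, C4/C5 as in 10) | COC(=O)C(C(=O)OC)[C@H](CO[Si](C)(C)C(C)(C)C)[C@@H](c2ccc(OCc3ccccc3)c(OCc3ccccc3)c2)OCc2ccc(OCc3ccccc3)c(OCc3ccccc3)c2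
F3 | step 4 | dimethyl 2-[3,4-bis(benzyloxy)phenyl]-3-{[(tert-butyldimethylsilyl)oxy]methyl}cycloprop-2-ene-1,1-dicarboxylate (cyclopropene diester) | COC(=O)C1(C(=O)OC)C(CO[Si](C)(C)C(C)(C)C)=C1c2ccc(OCc3ccccc3)c(OCc3ccccc3)c2
F0 | step 10 | none | none
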